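The numbers in the tables were computed for substances that don't exist, and the scatter is random.

I began with a subtraction: whatever in a run was neither solid L nor G stood dissolved.

| flask | L | Q | remark |
|---|---|---|---|
| north-west | 12 mM | 0.01 mol% | the very flask that is asked about, followed so far |
| north | 12 mM | 0.005 mol% | run made earlier |
| flask | 12 mM | 0.01 mol% |  |

| run | time / min | G / % | L / % |
|---|---|---|---|
| north-west | 2.50 | 0 | 98.3 |
| north-west | 8.00 | 2.1 | 96.5 |
| north-west | 15.0 | 5.8 | 92.7 |
| north-west | 20.0 | 9.1 | 89.9 |
| north-west | 30.0 | 13.4 | 84.4 |
| north-west | 40.0 | 18.4 | 79.5 |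
| north-west | 50.0 | 23.5 | 74.7 |
| north | 5.00 | 1.0 | 96.7 |
| north | 12.0 | 3.3 | 94.2 |
| north | 25.0 | 8.0 | 87.1 |
| north | 40.0 | 16.7 | 81.2 |
| north | 50.0 | 21.5 | 75.1 |
| north | 60.0 | 25.9 | 71.1 |
| north | 80.0 | 36.7 | 61.7 |

(scatter of a reading: 0.5 percentage points)

- solid, in amounts per volume of the solution: L
- at the start none of L is in solution
- what has only dissolved of L counts as not reacted

- apparent order in Q when 50% of the L are converted (what has only dissolved counts as not reacted) (percent change of the rate of making G for one percent more Q charged)
- factor on the rate of making G when 50% of the L are converted (what has only dissolved counts as not reacted) if Q is charged twice over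

The decision for the next run was whether to charge Q twice over. I took the mean dissolved fraction of the charge and the slope of G, from 15.0 min on in the north-west run and from 25.0 min on in the north run:

north-west: dissolved 1.72%, rate 0.303 h⁻¹

north: dissolved 3.00%, rate 0.313 h⁻¹

The north-west rate, at 0.01 mol% of Q, read about the same as the north rate at 0.005 mol%; their ratio read 0.968, so I left Q at 0.01 mol%.

Then I followed one molecule of L and asked how long it stayed dissolved before it became G. In the north-west run, the dissolved fraction over the rate of making G gave my waiting time in solution:

waiting time = 1.72% / 0.303 h⁻¹ = 3.40 min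

At the north-west rate I reckoned 3.30 h for the whole charge to pass, far longer than the waiting time, so I took leaving the solid as the rate-limiting step.

The forecast gave an order of 0.05 (0 to 0.2) and a factor of 1.03 (1 to 1.13): “Raising Q only lowers the small pool, which slightly increases the dissolution driving force.” My ratio, a reading that carried their scatter of 0.5 percentage points, stood lower than its factor.

The flask gave an order in Q of 0.032 and a factor of 1.02 for Q charged twice over, with Z, the dissolved L, at 1.66% of the charge after 1.00 h and 1.66% after 2.00 h, on either side of the 1.70 h at which 50% conversion stood.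

D → Q + G (k = 435 min⁻¹); L ⇌ Z, rate k2*(cs2 - [Z]) while solid is left; crystals form when [Z] > cs2 (solubility = 7.00 mM, k = 0.00895 min⁻¹); Z + Q ⇌ D (K = 1500 L mol⁻¹, k = 5.15 × 10⁵ L mol⁻¹ min⁻¹) My waiting time, multiplied by the rate of 0.304 h⁻¹ at 50% conversion, put 1.72% of the charge in solution in this flask. For the north run, with half the Q, I took a waiting time of 6.80 min; at its rate of 0.313 h⁻¹ that put 3.55% in solution, and its readings gave 3.00%.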